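**Plan**

1. Cuts: the C2'–CH2 bond between the quinone ring and the acyloxymethyl carbon (union of the complete drimane/epoxy-ring unit with the complete hydroxymethylglutarate unit); the C11–C5' bond (drimane CH2 to the ring, made at the arene stage); the ester C–O bond to a stannylmethyl carrier; the C11–C12 bond of sclareolide.
2. Enabling feature: with the ring held as its C1' dimethyl ketal, C2' is the β-carbon of the C4' enone (a vinylogous acyl bromide that adds readily to zerovalent palladium), and the CH2 to be attached sits between that sp2 carbon and an ester oxygen, so it can travel as an α-acyloxymethyl–tin nucleophile carrying the whole side chain. The same ketal leaves C6' as the only unsubstituted β-carbon, which sends the peroxide to C5'=C6'.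
3. Forward order: sclareolide → 11-iodo-8α-formate → arylation at C11 → C8=C12 by dehydration → phenol oxidation to the para-quinone monoketal → C5'/C6' epoxide → side-chain union at C2' → unmasking of C1'=O and CO2H in one operation.
4. Stereochemistry: C5, C9, C10 come from (+)-sclareolide and are never touched. Side-chain C3 comes from (R)-mevalonolactone (its CH2OH carbon becomes the ester carbonyl, its lactone carbonyl the free acid). The epoxide is set by catalyst-controlled phase-transfer epoxidation.
5. Helpers and their removal: C8 formate (→ OH → alkene), aryl pivalate, C1' ketal and SEM ester (both fall in the last step), tin (lost in the union).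

Key step: step 13

Numbering used below: drimane numbering for the decalin (C11 = CH2 link on C9, C12 = carbon on C8; natural 5α-H, 9β-C11, 10β-CH3 series). Ring atoms are C1'(=O), C2'(bears CH2O), C3'(H), C4'(=O), C5'(epoxide carbon bearing C11), C6'(epoxide CH). SEM = [2-(trimethylsilyl)ethoxy]methyl.

**Route**

Step 1
Reactants: 1 (+)-sclareolide
Product: 2 sclareolide lactol (C12 hemiacetal, both anomers)
Conditions: i-Bu2AlH, CH2Cl2, −78 °C; aqueous work-up
Reagents that add atoms: none
Why: Partial hydride reduction of a γ-lactone to its lactol stops at the tetrahedral aluminate at −78 °C; no drimane stereocentre is touched and the new anomeric centre is irrelevant because C12 is excised in the next step.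

Step 2
Reactants: 2 sclareolide lactol
Product: 4 11-iododriman-8α-yl formate, via lactol hypoiodite 3 (not isolated)
Conditions: PhI(OAc)2, I2, cyclohexane, visible light, 40 °C
Reagents that add atoms: iodine (II)
Why: Suárez hypoiodite fragmentation, in which the C12 O-radical cleaves the C11–C12 bond so that the C8 oxygen is left as a formate and the primary C11 radical is trapped by iodine, C8 and C9 keeping their configuration because neither becomes a radical centre.

Step 3
Reactants: 5 3-bromo-4-methoxyphenol
Product: 6 5-bromo-2-iodo-4-methoxyphenol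
Conditions: N-iodosuccinimide, TsOH (cat.), MeCN, 0 °C to rt
Reagents that add atoms: N-iodosuccinimide (O=C1CCC(=O)N1I)
Why: Electrophilic aromatic iodination is directed by the free hydroxyl (the stronger donor) to its unhindered ortho position, the other ortho site being flanked by bromine.

Step 4
Reactants: 6 5-bromo-2-iodo-4-methoxyphenol
Product: 7 5-bromo-2-iodo-4-methoxyphenyl pivalate
Conditions: t-BuCOCl, Et3N, DMAP (cat.), CH2Cl2, 0 °C
Reagents that add atoms: pivaloyl chloride (CC(C)(C)C(=O)Cl)
Why: DMAP-catalysed O-acylation masks the acidic phenol as a hindered ester that is inert to the nickel coupling and to the later dehydration.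

Step 5
Reactants: 4 11-iododriman-8α-yl formate, 7 5-bromo-2-iodo-4-methoxyphenyl pivalate
Product: 8 5-bromo-2-(8α-formyloxydriman-11-yl)-4-methoxyphenyl pivalate
Conditions: NiBr2(dme) (10 mol%), 4,4'-di-tert-butyl-2,2'-bipyridine, Mn powder, NaI (cat.), DMA, 40 °C
Reagents that add atoms: none
Why: Nickel-catalysed reductive cross-electrophile coupling, in which the aryl C–I bond adds to low-valent nickel much faster than C–Br and the C11 radical from 4 is captured by the aryl–nickel species, C9 keeping its configuration because it is never a radical or carbanion centre.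

Step 6
Reactants: 8 5-bromo-2-(8α-formyloxydriman-11-yl)-4-methoxyphenyl pivalate
Product: 9 5-bromo-2-(8α-hydroxydriman-11-yl)-4-methoxyphenyl pivalate
Conditions: K2CO3 (cat.), MeOH, 0 °C
Reagents that add atoms: none
Why: Base-catalysed transesterification removes the unhindered formyl group far faster than the hindered aryl pivalate.

Step 7
Reactants: 9 5-bromo-2-(8α-hydroxydriman-11-yl)-4-methoxyphenyl pivalate
Product: 11 5-bromo-2-(drim-8(12)-en-11-yl)-4-methoxyphenyl pivalate, via C8 chlorosulfite 10 (not isolated)
Conditions: SOCl2, pyridine, CH2Cl2, −78 °C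
Reagents that add atoms: none
Why: Dehydration of the tertiary alcohol through its chlorosulfite by E2 elimination; the equatorial 8α leaving group has no antiperiplanar ring hydrogen, so the hydrogen is taken from the axial C12 methyl and the exocyclic C8=C12 alkene should predominate.

Step 8
Reactants: 11 5-bromo-2-(drim-8(12)-en-11-yl)-4-methoxyphenyl pivalate
Product: 13 5-bromo-2-(drim-8(12)-en-11-yl)-4,4-dimethoxycyclohexa-2,5-dien-1-one, via free phenol 12 (not isolated)
Conditions: NaOMe, MeOH, rt; AcOH; then PhI(OAc)2, 0 °C
Reagents that add atoms: methanol (CO)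
Why: Methanolysis of the aryl ester followed by PhI(OAc)2 oxidative dearomatisation of the para-methoxyphenol, in which methanol traps the phenoxenium ion at the methoxy-bearing carbon and so places the ketone at C4' next to the C5' substituent and the ketal at C1'.

Step 9
Reactants: 13 5-bromo-2-(drim-8(12)-en-11-yl)-4,4-dimethoxycyclohexa-2,5-dien-1-one
Product: 14 (1R,6S)-4-bromo-1-(drim-8(12)-en-11-yl)-5,5-dimethoxy-7-oxabicyclo[4.1.0]hept-3-en-2-one (5'R,6'S in ring numbering)
Conditions: t-BuOOH (decane), N-benzylcinchoninium chloride (20 mol%), aq. NaOH (cat.), toluene, 0 °C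
Reagents that add atoms: tert-butyl hydroperoxide (CC(C)(C)OO)
Why: Asymmetric phase-transfer Weitz–Scheffer epoxidation, in which the peroxide anion adds to C6' (the only unsubstituted β-carbon, C2' carrying bromine and being flanked by the ketal) and the C5' enolate closes the cis epoxide; the face is set by ion pairing with the cinchona ammonium cation (catalyst control, the drimane being insulated by C11), the cinchonine-derived salt being selected for the (5'R,6'S) epoxide and its pseudo-enantiomer giving the opposite face.

Step 10
Reactants: 15 (R)-mevalonolactone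
Product: 17 [2-(trimethylsilyl)ethoxy]methyl (3R)-3,5-dihydroxy-3-methylpentanoate (SEM mevalonate), via potassium (R)-mevalonate 16 (not isolated)
Conditions: KOH (1.0 equiv), H2O/MeOH, rt; evaporate; SEMCl, DMF, 0 °C
Reagents that add atoms: potassium hydroxide ([K+].[OH-]); 2-(trimethylsilyl)ethoxymethyl chloride (C[Si](C)(C)CCOCCl)
Why: Saponification of the δ-lactone and SN2 O-alkylation of the carboxylate free the C5 hydroxyl while masking C1 as an ester cleavable by HF, the tertiary carbinol centre being untouched.

Step 11
Reactants: 17 SEM mevalonate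
Product: 18 (3R)-3-hydroxy-3-methyl-5-oxo-5-{[2-(trimethylsilyl)ethoxy]methoxy}pentanoic acid
Conditions: TEMPO (cat.), NaOCl (cat.), NaClO2, MeCN/phosphate buffer (pH 6.7), 35 °C
Reagents that add atoms: sodium chlorite ([Na+].[O-]Cl=O)
Why: TEMPO-catalysed Anelli-type oxidation with chlorite as terminal oxidant takes the primary alcohol to the acid at near-neutral pH without touching the tertiary alcohol or the SEM ester, turning the mevalonate C5 into the carboxyl that will carry the ester.

Step 12
Reactants: 18 mono-SEM ester acid
Product: 20 1-[(tributylstannyl)methyl] 5-{[2-(trimethylsilyl)ethoxy]methyl} (3S)-3-hydroxy-3-methylpentanedioate, via caesium carboxylate 19 (not isolated)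
Conditions: Cs2CO3 (0.55 equiv), DMF, rt; Bu3SnCH2I
Reagents that add atoms: tributyl(iodomethyl)stannane (CCCC[Sn](CCCC)(CCCC)CI)
Why: Carboxylate SN2 alkylation with the α-stannyl iodide gives the α-acyloxymethylstannane without activating the β-hydroxy acid, so β-lactone formation and dehydration are avoided and C3 is untouched (the descriptor changes only through CIP priorities).

Step 13
Reactants: 14 bromo-epoxy-enone ketal, 20 α-acyloxymethylstannane
Product: 21 compound 14 with Br at C2' replaced by CH2–O–C(=O)CH2C(CH3)(OH)CH2CO2SEM (side-chain C3 configured as in 20)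
Conditions: Pd2(dba)3 (5 mol%), AsPh3 (20 mol%), CuI (20 mol%), NMP, 60 °C
Reagents that add atoms: none
Why: Migita–Kosugi–Stille coupling: zerovalent palladium inserts into the C2'–Br bond of 14, which as the β-position of the C4' enone is a vinylogous acyl bromide, the CH2 group of 20 is transferred from tin (helped by CuI and by coordination of its own ester carbonyl to tin), and reductive elimination forms the C2'–CH2 bond. The closest known reaction type is the palladium-catalysed hydroxymethylation and acyloxymethylation of alkenyl and aryl halides with Bu3SnCH2OR reagents, including halo-enones of the epoxyquinol series. No ring is closed and no stereocentre is formed; the epoxide centres, the drimane centres and side-chain C3 are remote from the reacting atoms and should pass through unchanged. The step needs transfer of the oxygenated CH2 in preference to butyl, which the α-oxygen and the chelating carbonyl secure, and reaction at C2' only, which is secured because 14 has no other carbon–halogen bond. The weak donor AsPh3 should keep palladium from ionising the allylic ester present in the product, and the neutral, fluoride-free conditions leave the epoxy ketone, the ketal and the SEM ester intact.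

Step 14
Reactants: 21 coupled SEM ester ketal
Product: 23 4'-oxomacrophorin D, via ketal acid 22 (not isolated)
Conditions: 48% aq. HF, MeCN, 0 °C to rt
Reagents that add atoms: water (O)
Why: Fluoride-induced fragmentation of the SEM ester and acid hydrolysis of the C1' dimethyl ketal to the enedione should both proceed under these mild HF conditions, which spare the epoxy ketone, the exocyclic alkene and the allylic ester and affect no stereocentre.

**Compound list**

1 | (+)-sclareolide | C[C@@]12CC[C@H]3C(C)(C)CCC[C@]3(C)[C@H]1CC(=O)O2 | starting material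
2 | sclareolide lactol (C12 hemiacetal, both anomers) | C[C@@]12CC[C@H]3C(C)(C)CCC[C@]3(C)[C@H]1CC(O)O2 | intermediate
3 | lactol hypoiodite | C[C@@]12CC[C@H]3C(C)(C)CCC[C@]3(C)[C@H]1CC(OI)O2 | intermediate (not isolated)
4 | 11-iododriman-8α-yl formate | C[C@@]1(OC=O)CC[C@H]2C(C)(C)CCC[C@]2(C)[C@H]1CI | intermediate
5 | 3-bromo-4-methoxyphenol | COc1ccc(O)cc1Br | starting material
6 | 5-bromo-2-iodo-4-methoxyphenol | COc1cc(I)c(O)cc1Br | intermediate
7 | 5-bromo-2-iodo-4-methoxyphenyl pivalate | COc1cc(I)c(OC(=O)C(C)(C)C)cc1Br | intermediate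
8 | 5-bromo-2-(8α-formyloxydriman-11-yl)-4-methoxyphenyl pivalate | C[C@@]1(OC=O)CC[C@H]2C(C)(C)CCC[C@]2(C)[C@H]1Cc1cc(OC)c(Br)cc1OC(=O)C(C)(C)C | intermediate
9 | 5-bromo-2-(8α-hydroxydriman-11-yl)-4-methoxyphenyl pivalate | C[C@@]1(O)CC[C@H]2C(C)(C)CCC[C@]2(C)[C@H]1Cc1cc(OC)c(Br)cc1OC(=O)C(C)(C)C | intermediate
10 | C8 chlorosulfite of 9 | C[C@@]1(OS(=O)Cl)CC[C@H]2C(C)(C)CCC[C@]2(C)[C@H]1Cc1cc(OC)c(Br)cc1OC(=O)C(C)(C)C | intermediate (not isolated)
11 | 5-bromo-2-(drim-8(12)-en-11-yl)-4-methoxyphenyl pivalate | C=C1CC[C@H]2C(C)(C)CCC[C@]2(C)[C@H]1Cc1cc(OC)c(Br)cc1OC(=O)C(C)(C)C | intermediate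
12 | 5-bromo-2-(drim-8(12)-en-11-yl)-4-methoxyphenol | C=C1CC[C@H]2C(C)(C)CCC[C@]2(C)[C@H]1Cc1cc(OC)c(Br)cc1O | intermediate (not isolated)
13 | 5-bromo-2-(drim-8(12)-en-11-yl)-4,4-dimethoxycyclohexa-2,5-dien-1-one | C=C1CC[C@H]2C(C)(C)CCC[C@]2(C)[C@H]1CC1=CC(OC)(OC)C(Br)=CC1=O | intermediate
14 | (1R,6S)-4-bromo-1-(drim-8(12)-en-11-yl)-5,5-dimethoxy-7-oxabicyclo[4.1.0]hept-3-en-2-one | C=C1CC[C@H]2C(C)(C)CCC[C@]2(C)[C@H]1C[C@@]12O[C@@H]1C(OC)(OC)C(Br)=CC2=O | intermediate
15 | (R)-mevalonolactone | C[C@@]1(O)CCOC(=O)C1 | starting material
16 | potassium (R)-mevalonate | C[C@@](O)(CCO)CC(=O)[O-].[K+] | intermediate (not isolated)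
17 | [2-(trimethylsilyl)ethoxy]methyl (3R)-3,5-dihydroxy-3-methylpentanoate | C[C@@](O)(CCO)CC(=O)OCOCC[Si](C)(C)C | intermediate
18 | (3R)-3-hydroxy-3-methyl-5-oxo-5-{[2-(trimethylsilyl)ethoxy]methoxy}pentanoic acid | C[C@@](O)(CC(=O)O)CC(=O)OCOCC[Si](C)(C)C | intermediate
19 | caesium salt of 18 | C[C@@](O)(CC(=O)[O-])CC(=O)OCOCC[Si](C)(C)C.[Cs+] | intermediate (not isolated)
20 | 1-[(tributylstannyl)methyl] 5-{[2-(trimethylsilyl)ethoxy]methyl} (3S)-3-hydroxy-3-methylpentanedioate | C[C@@](O)(CC(=O)OC[Sn](CCCC)(CCCC)CCCC)CC(=O)OCOCC[Si](C)(C)C | intermediate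
21 | SEM ester of 22 (14 with Br replaced by the SEM-protected hydroxymethylglutaryloxymethyl group) | C=C1CC[C@H]2C(C)(C)CCC[C@]2(C)[C@H]1C[C@@]12O[C@@H]1C(OC)(OC)C(COC(=O)C[C@@](C)(O)CC(=O)OCOCC[Si](C)(C)C)=CC2=O | intermediate
22 | C1' dimethyl ketal of 4'-oxomacrophorin D (free acid) | C=C1CC[C@H]2C(C)(C)CCC[C@]2(C)[C@H]1C[C@@]12O[C@@H]1C(OC)(OC)C(COC(=O)C[C@@](C)(O)CC(=O)O)=CC2=O | intermediate (not isolated)
23 | 4'-oxomacrophorin D ((5'R,6'S)-epoxide, (3S)-hydroxymethylglutarate monoester) | C=C1CC[C@H]2C(C)(C)CCC[C@]2(C)[C@H]1C[C@@]12O[C@@H]1C(=O)C(COC(=O)C[C@@](C)(O)CC(=O)O)=CC2=O | target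

**Step count and risks**

Total step count: 14. Longest linear sequence: 9 steps (steps 1, 2, 5, 6, 7, 8, 9, 13, 14, from 1 to 23).

Steps most likely to fail:

Step 13. The sp3 α-acyloxymethyl group may transfer from tin too slowly at the hindered C2' position next to the ketal, so that butyl transfer, protodestannylation or reduction of the C–Br bond compete. The fallback sets out from 14: the one-carbon reagent (tributylstannyl)methanol is coupled instead (Pd(PPh3)4, dioxane, 80 °C), which should give the hydroxymethyl enone F1. Its primary alcohol is then acylated with acid 18 under Steglich conditions (EDC·HCl, DMAP, CH2Cl2), which returns to the route at 21.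

Step 9. Facial selectivity may be poor because the dienone is flat and the catalyst must override a remote chiral group, and peroxide may also attack C2' with loss of bromide. The fallback sets out from 13 and uses auxiliary control in place of catalyst control: ketal exchange with (2R,4R)-pentane-2,4-diol (PPTS, benzene, molecular sieves) should give the C2-symmetric spiroketal F2. Epoxidation with Ph3COOH and KN(SiMe3)2 (THF, −78 °C), in which the diol methyl groups shield one face at C6', should give the epoxide F3; the diol antipode is the lever for the facial sense. Coupling of F3 with 20 under the conditions of step 13 should give the coupled ketal F4, and aqueous HF in MeCN cleaves the auxiliary ketal and the SEM ester and returns to the route at 23.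

Step 5. Capture of the hindered, neopentyl-like C11 radical may be slow, leading to reduction or dimerisation, and chemoselectivity between C–I and C–Br may erode. The fallback sets out from 4 and replaces the radical coupling by a two-electron organometallic one: zinc insertion (Zn dust, LiCl, THF, 40 °C) should give the alkylzinc iodide F5. Negishi coupling of F5 with 7 at the C–I bond (Pd(OAc)2, SPhos, THF, rt) returns to the route at 8.

**Further compounds**

F1 | step 13 | (1R,6S)-1-(drim-8(12)-en-11-yl)-4-(hydroxymethyl)-5,5-dimethoxy-7-oxabicyclo[4.1.0]hept-3-en-2-one | C=C1CC[C@H]2C(C)(C)CCC[C@]2(C)[C@H]1C[C@@]12O[C@@H]1C(OC)(OC)C(CO)=CC2=O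
F2 | step 9 | (2R,4R)-pentane-2,4-diyl ketal analogue of 13 | C=C1CC[C@H]2C(C)(C)CCC[C@]2(C)[C@H]1CC1=CC3(O[C@H](C)C[C@@H](C)O3)C(Br)=CC1=O
F3 | step 9 | (5'R,6'S)-epoxide of F2 | C=C1CC[C@H]2C(C)(C)CCC[C@]2(C)[C@H]1C[C@@]12O[C@@H]1C3(O[C@H](C)C[C@@H](C)O3)C(Br)=CC2=O
F4 | step 9 | product of coupling F3 with 20 (pentanediyl ketal analogue of 21) | C=C1CC[C@H]2C(C)(C)CCC[C@]2(C)[C@H]1C[C@@]12O[C@@H]1C3(O[C@H](C)C[C@@H](C)O3)C(COC(=O)C[C@@](C)(O)CC(=O)OCOCC[Si](C)(C)C)=CC2=O
F5 | step 5 | (8α-formyloxydriman-11-yl)zinc iodide | C[C@@]1(OC=O)CC[C@H]2C(C)(C)CCC[C@]2(C)[C@H]1C[Zn]I
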